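The gamma flask was slow. After 40.0 min its left-handed product stood at 15%, less than the 20% conversion in question.

| flask | left-handed substrate | right-handed substrate | partner | free catalyst | remark |
|---|---|---|---|---|---|
| gamma | 0.085 M | 0.085 M | 0.128 M | 4.2 mM | the very flask that is asked about, followed so far |
| eta | 0.085 M | 0.085 M | 0.086 M | 4.2 mM | run made earlier |
| flask | 0.085 M | 0.085 M | 0.128 M | 4.2 mM |  |

| run | time / min | left-handed product / % |
|---|---|---|
| gamma | 3.00 | 4 |
| gamma | 4.00 | 3 |
| gamma | 6.00 | 2 |
| gamma | 10.0 | 5 |
| gamma | 15.0 | 7 |
| gamma | 25.0 | 11 |
| gamma | 40.0 | 15 |
| eta | 2.00 | 0 |
| eta | 6.00 | 3 |
| eta | 10.0 | 6 |
| eta | 15.0 | 8 |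
| eta | 20.0 | 6 |
| eta | 30.0 | 11 |
| eta | 40.0 | 11 |

(scatter of a reading: 1.5 percentage points)

* apparent order in partner when 20% of the left-handed substrate and right-handed substrate together are converted (percent change of the rate of making left-handed product for one percent more partner charged)

- free catalyst is single-handed; left-handed substrate and right-handed substrate are mirror images of each other, charged as a racemate, each of them at the stated concentration
- the analysis behind the earlier runs scatters by 1.5 percentage points, standard deviation

I compared charges at equal conversion, not at equal time. That froze the substrates, which I took to stand at the same fractions at that mark in both charges.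

First I took the main step by itself: partner, left-handed substrate and free catalyst make left-handed product, at a rate proportional to each. I assumed one partner per turnover. In the gamma flask partner then stood at 73.4% of its charge at the mark. Extra charge is not consumed by the mark, so one percent more charge raises what stands there by more than one percent. I called this the partner lever, the charge divided by what stands at the mark: 1.36. At 40.0 min the gamma reading over the eta reading was 1.36, against a charge ratio of 1.49. These are amounts at equal time, each with a scatter of 1.5 percentage points, so I took them as no test of the lever.

Then I added a path for the right-handed substrate. Conversion counts both hands, and a turnover of either takes one partner, so the lever stayed put.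

Then came the rest, a catalyst that might wear out with time. With such wear I expected more partner to reach the mark sooner, with more catalyst still working, and so an order above the lever. I did not size that wear from these readings. I committed to the lever as my number, expecting the order to lie above it.

The forecast gave 0.35, less than my number, holding that “the initial order is near zero”.

The simulation gave 1.9, with the mark reached at 0.872 h.

    partner + free catalyst + left-handed substrate → free catalyst + left-handed product (k = 0.450 M⁻² s⁻¹)
    partner + free catalyst + right-handed substrate → free catalyst + right-handed product (k = 0.0150 M⁻² s⁻¹)
    free catalyst ⇌ dormant form (K = 0.320, k = 1.50 × 10⁻⁴ s⁻¹)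
    free catalyst → spent catalyst (k = 1.00 × 10⁻⁴ s⁻¹)

At 0.750 h, shortly before that mark, the flask held 62.2% of its catalyst as free catalyst, 16.9% as dormant form and 20.9% as spent catalyst. Of the order, the partner lever gives 1.36, and 0.540 remains above it.

(All runs come from a simulation for substances that don't exist; the scatter is artificial.)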